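**Retrosynthetic overview**
1. The 4-OMe group goes on last, by oxidative methoxylation of the 4-unsubstituted 6,7-catechol (C4 is its only free ring carbon). With 4-OMe in place, the Z alkene is the thermodynamic isomer.
2. The benzylidene carbon comes from benzaldehyde, by Knoevenagel condensation on the lactone CH2.
3. Key disconnection: benzene ring A and lactone ring B are cut together to two acyclic pieces (bonds C4–C5, C7–C7a, O1–C2). Forward, this is a [3+3] Knoevenagel/Dieckmann aromatisation with lactonisation in the same pot.
4. The pieces are a 1-methoxy-2,4-diketone (benzylacetone + methyl methoxyacetate) and a formylsuccinate (diethyl succinate + ethyl formate). Each is made by one Claisen condensation.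
5. Ring order: both phenyl rings are bought, rings A and B form together in step 3, and no ring is made afterwards.

Assumption: the target has no stereocentre and is achiral, so "single enantiomer" is read as the single alkene isomer drawn, Z (phenyl cis to the lactone C=O).
Benzofuranone numbering (O1, C2, C3, C3a, C4–C7, C7a) is used for these atoms throughout, including in the acyclic precursors.

**Step 1**
Reactants: 1 4-phenylbutan-2-one (benzylacetone); 2 methyl 2-methoxyacetate
Product: 3 1-methoxy-6-phenylhexane-2,4-dione
Conditions: NaH (2.2 equiv), 2 (1.5 equiv), THF, 0 °C to reflux; then aq. HCl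
Reagents that add atoms: none
Why: Crossed Claisen condensation in which the ketone enolate is acylated at its unhindered methyl terminus and irreversible deprotonation of the 1,3-diketone drives the equilibrium; no stereocentre is created.

**Step 2**
Reactants: 4 diethyl succinate; 5 ethyl formate
Product: 6 diethyl 2-formylsuccinate (racemic, largely enolised)
Conditions: NaOEt (1.1 equiv), Et2O, 0 °C to rt; then cold dilute HCl
Reagents that add atoms: none
Why: Crossed Claisen formylation with the non-enolisable and most electrophilic ester, driven by the stabilised formyl-ester enolate; the new stereocentre is labile (enol) and is erased in step 3, so the racemate is used.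

**Step 3 (key step)**
Reactants: 3 1-methoxy-6-phenylhexane-2,4-dione; 6 diethyl 2-formylsuccinate
Product: 10 6,7-dihydroxy-5-(3-phenylpropanoyl)benzofuran-2(3H)-one, via Knoevenagel adduct 7 (not isolated), via resorcinol ester 8 (not isolated), via 7-O-methyl lactone 9 (not isolated)
Conditions: a) piperidine (10 mol %), AcOH (20 mol %), toluene, reflux, Dean–Stark; b) solvent swap, NaOEt (3.5 equiv), EtOH, reflux, N2; c) evaporate, 48 % aq. HBr/AcOH, reflux
Reagents that add atoms: none
Why: Proposed new method: the central CH2 of 3 (pKa about 9) condenses with the aldehyde of 6 (Knoevenagel) to give 7, ethoxide then enolises the C6 ketone towards the MeO-bearing CH2 (about 2 pK units more acidic than the PhCH2CH2-side CH2) and this carbon attacks the ester on C3a in a 6-exo Dieckmann-type closure of a 5-oxo ester, the resulting 2-methoxycyclohexenedione tautomerises irreversibly to resorcinol 8 (ring A), and hot HBr/AcOH closes the ortho-hydroxyarylacetic ester to the five-membered lactone (ring B) and cleaves the doubly flanked 7-OMe; the closest known reaction types are the Michael–Dieckmann resorcinol synthesis from acetonedicarboxylates and alkynoates and the base cyclisation of 5-oxo esters to cyclohexane-1,3-diones, and the stereocentre of 6 becomes sp2.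

**Step 4**
Reactants: 10 6,7-dihydroxy-5-(3-phenylpropanoyl)benzofuran-2(3H)-one; 11 benzaldehyde
Product: 12 (E)-3-benzylidene-6,7-dihydroxy-5-(3-phenylpropanoyl)benzofuran-2(3H)-one
Conditions: 11 (1.1 equiv), piperidine (10 mol %), AcOH (10 mol %), toluene, reflux, Dean–Stark, N2
Reagents that add atoms: none
Why: Knoevenagel condensation in which only C3 reacts, because the lactone CH2 (its enolate is an aromatic 2-oxidobenzofuran, pKa about 13) is far more acidic than the ketone CH2; the E isomer (phenyl on the C4–H side) predominates, which does not matter because step 5 resets the geometry.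

**Step 5**
Reactants: 12 (E)-3-benzylidene-6,7-dihydroxy-5-(3-phenylpropanoyl)benzofuran-2(3H)-one
Product: 16 (Z)-3-benzylidene-6,7-dihydroxy-4-methoxy-5-(3-phenylpropanoyl)benzofuran-2(3H)-one, via ortho-quinone 13 (not isolated), via methoxy-ortho-quinone 14 (not isolated), via E isomer 15 (not isolated)
Conditions: PhI(OAc)2 (2.1 equiv), MeOH/CH2Cl2 1:4, −20 to 0 °C; then aq. Na2S2O4; then I2 (5 mol %), CH2Cl2, daylight, rt
Reagents that add atoms: methanol (CO)
Why: Proposed new method: PhI(OAc)2 oxidises the catechol to the 3-acyl-ortho-quinone 13, whose only unsubstituted ring carbon C4 is β to both the C6 ring carbonyl and the side-chain ketone, so methanol adds there and the adduct tautomerises to the methoxycatechol, which is more electron-rich and is re-oxidised (hence 2 equiv) to 14 that has no free ring position left, dithionite returns the catechol 15, and iodine-catalysed equilibration relieves the clash between 4-OMe and the phenyl ring to give the Z alkene; the closest known reaction types are the anodic or hypervalent-iodine methoxylation of catechols and phenols by Michael addition of methanol to the quinone, and I2-catalysed alkene equilibration.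

**Compound list**
1 | 4-phenylbutan-2-one | CC(=O)CCc1ccccc1 | starting material
2 | methyl 2-methoxyacetate | COCC(=O)OC | starting material
3 | 1-methoxy-6-phenylhexane-2,4-dione | COCC(=O)CC(=O)CCc1ccccc1 | intermediate
4 | diethyl succinate | CCOC(=O)CCC(=O)OCC | starting material
5 | ethyl formate | CCOC=O | starting material
6 | diethyl 2-formylsuccinate (racemic) | CCOC(=O)CC(C=O)C(=O)OCC | intermediate
7 | diethyl 2-[2-(2-methoxyacetyl)-3-oxo-5-phenylpent-1-en-1-yl]succinate (racemic, E/Z mixture) | CCOC(=O)CC(C=C(C(=O)COC)C(=O)CCc1ccccc1)C(=O)OCC | intermediate (not isolated)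
8 | ethyl 2-[2,4-dihydroxy-3-methoxy-5-(3-phenylpropanoyl)phenyl]acetate | CCOC(=O)Cc1cc(C(=O)CCc2ccccc2)c(O)c(OC)c1O | intermediate (not isolated)
9 | 6-hydroxy-7-methoxy-5-(3-phenylpropanoyl)benzofuran-2(3H)-one | COc1c(O)c(C(=O)CCc2ccccc2)cc2c1OC(=O)C2 | intermediate (not isolated)
10 | 6,7-dihydroxy-5-(3-phenylpropanoyl)benzofuran-2(3H)-one | Oc1c(O)c(C(=O)CCc2ccccc2)cc2c1OC(=O)C2 | intermediate
11 | benzaldehyde | O=Cc1ccccc1 | starting material
12 | (E)-3-benzylidene-6,7-dihydroxy-5-(3-phenylpropanoyl)benzofuran-2(3H)-one | Oc1c(O)c(C(=O)CCc2ccccc2)cc2c1OC(=O)/C2=C/c1ccccc1 | intermediate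
13 | (E)-3-benzylidene-5-(3-phenylpropanoyl)benzofuran-2,6,7(3H)-trione | O=C1C(=O)C(C(=O)CCc2ccccc2)=CC2=C1OC(=O)/C2=C/c1ccccc1 | intermediate (not isolated)
14 | (E)-3-benzylidene-4-methoxy-5-(3-phenylpropanoyl)benzofuran-2,6,7(3H)-trione | O=C1C(=O)C(C(=O)CCc2ccccc2)=C(OC)C2=C1OC(=O)/C2=C/c1ccccc1 | intermediate (not isolated)
15 | (E)-3-benzylidene-6,7-dihydroxy-4-methoxy-5-(3-phenylpropanoyl)benzofuran-2(3H)-one | Oc1c(O)c(C(=O)CCc2ccccc2)c(OC)c2c1OC(=O)/C2=C/c1ccccc1 | intermediate (not isolated)
16 | (Z)-3-benzylidene-6,7-dihydroxy-4-methoxy-5-(3-phenylpropanoyl)benzofuran-2(3H)-one | COc1c(C(=O)CCc2ccccc2)c(O)c(O)c2c1/C(=C/c1ccccc1)C(=O)O2 | target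

**Step count and risks**
Total steps: 5. Longest linear sequence: 4 (steps 1, 3, 4, 5).

The steps most likely to fail are, in order, step 3, step 5 and step 4.

Step 3 carries the most risk.
- The closure needs the singly activated MeO–CH2 carbon of the already anionic adduct 7 to attack an ester.
- The CH2 on the PhCH2CH2 side can close a ring of the same size, giving an isomeric benzyl-substituted resorcinol.
- Ethoxide can also cleave the diketone by a retro-Claisen reaction.

The fallback sets out from 2. It is condensed (NaH, THF) with commercial (E)-4-phenylbut-3-en-2-one in place of 1 to give (E)-1-methoxy-6-phenylhex-5-ene-2,4-dione F1. The styryl side of this diketone has no enolisable CH2, so only the MeO-bearing carbon can close the ring. The same sequence with 6, finished with aq. HCl instead of HBr, gives 5-[(E)-cinnamoyl]-6-hydroxy-7-methoxybenzofuran-2(3H)-one F2. Hydrogenation over Pd/C then saturates the enone and comes back to the route at 9, which HBr/AcOH converts into 10.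

Step 5 is the second risk.
- Quinones 13 and 14 carry an activated enol-ester lactone that methanol may open.
- Methanol can also add to the benzylidene carbon.

The fallback sets out from 9, which is isolated by finishing step 3 with aq. HCl. Knoevenagel condensation with 11 gives (E)-3-benzylidene-6-hydroxy-7-methoxy-5-(3-phenylpropanoyl)benzofuran-2(3H)-one F3. PhI(OAc)2 (1.05 equiv) in MeOH converts this guaiacol into the isolable ortho-quinone monoketal (E)-3-benzylidene-7,7-dimethoxy-5-(3-phenylpropanoyl)benzofuran-2,6(3H,7H)-dione F4. With a trace of TsOH in MeOH, methanol adds to C4 and one ketal methoxy group leaves. After the same I2 equilibration this gives (Z)-3-benzylidene-6-hydroxy-4,7-dimethoxy-5-(3-phenylpropanoyl)benzofuran-2(3H)-one F5. AlCl3–pyridine in CH2Cl2 then cleaves only the methoxy group next to the free 6-OH, through a five-membered aluminium chelate, and comes back to the route at 16.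

Step 4 is the third risk, because the free catechol under amine catalysis may suffer air oxidation and the lactone may undergo aminolysis. The fallback sets out from 10. It is heated with 11 in Ac2O/Et3N (Perkin–Oglialoro condensation), which acetylates both phenols in situ and gives (E)-3-benzylidene-2-oxo-5-(3-phenylpropanoyl)-2,3-dihydrobenzofuran-6,7-diyl diacetate F6. NH4OAc in aqueous MeOH removes the two aryl acetates and comes back to the route at 12.

**Further compounds**
F1 | step 3 | (E)-1-methoxy-6-phenylhex-5-ene-2,4-dione | COCC(=O)CC(=O)/C=C/c1ccccc1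
F2 | step 3 | 5-[(E)-cinnamoyl]-6-hydroxy-7-methoxybenzofuran-2(3H)-one | COc1c(O)c(C(=O)/C=C/c2ccccc2)cc2c1OC(=O)C2
F3 | step 5 | (E)-3-benzylidene-6-hydroxy-7-methoxy-5-(3-phenylpropanoyl)benzofuran-2(3H)-one | COc1c(O)c(C(=O)CCc2ccccc2)cc2c1OC(=O)/C2=C/c1ccccc1
F4 | step 5 | (E)-3-benzylidene-7,7-dimethoxy-5-(3-phenylpropanoyl)benzofuran-2,6(3H,7H)-dione | COC1(OC)C(=O)C(C(=O)CCc2ccccc2)=CC2=C1OC(=O)/C2=C/c1ccccc1
F5 | step 5 | (Z)-3-benzylidene-6-hydroxy-4,7-dimethoxy-5-(3-phenylpropanoyl)benzofuran-2(3H)-one | COc1c(C(=O)CCc2ccccc2)c(O)c(OC)c2c1/C(=C/c1ccccc1)C(=O)O2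
F6 | step 4 | (E)-3-benzylidene-2-oxo-5-(3-phenylpropanoyl)-2,3-dihydrobenzofuran-6,7-diyl diacetate | CC(=O)Oc1c(OC(C)=O)c(C(=O)CCc2ccccc2)cc2c1OC(=O)/C2=C/c1ccccc1
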